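A direct plan would grow the molecule ring by ring outward from ring C. The aryloxyacetone A1 would be condensed with sodium nitromalonaldehyde A2 to build the middle ring as a nitrophenol, and the same benzannulation would then build the sulfated ring. In each new ring an amino group would steer two bromines, as in the dibromoaniline A3, and would then be replaced by bromine or hydrogen through a diazonium salt. The weakest steps would be the benzannulations (impact-sensitive salt, days in aqueous alkali in which the aryloxy ketone could shed its phenoxide), the dediazoniations of hindered 2,6-dibromoanilines (hot acid and radicals beside a C–I bond), and the nitro reduction and methyl ether cycles, which would add length without complexity.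

The target's only iodine sits on ring C (bromoiodo ring) next to the carbon whose oxygen is bonded to C2 of ring B (tribromo ring; C1 carries the oxygen to the sulfated ring A). This C–I/C–O pair is the trace of an aryl shift: the route cuts the O–C2 bond of ring B and joins C2 instead to trivalent iodine in a diaryliodonium salt, whose ortho phenolate oxygen takes ring B from iodine. One operation forms the most hindered ether bond and leaves the iodine in place. All six bromines arrive in purchased arenes, so no ring is built from acyclic carbons, no amino group or diazonium salt is needed, and the sulfate travels as its neopentyl ester.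

Key step: step 7

Remark: the target is taken as the free hydrogen sulfate (achiral, no stereocentre), a strong acid prone to hydrolysis, so it is set free only in the last operation, cold and dry; compounds 1, 3, 7 and 10 are taken as purchasable.

Step 1
Reactants: 1 3,4,5-tribromophenol
Product: 2 3,4,5-tribromo-2-iodophenol
Conditions: NIS (1.05 equiv), CF3CO2H (0.3 equiv), MeCN, rt, 16 h, dark
Reagents that add atoms: N-iodosuccinimide, O=C1CCC(=O)N1I
Why: Electrophilic aromatic iodination of a phenol whose para carbon is blocked by bromine and whose two ortho carbons are equivalent, so one equivalent of NIS should give a single regioisomer, the first iodine slowing a second attack.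

Step 2
Reactants: 2 3,4,5-tribromo-2-iodophenol; 3 3,5-dibromo-2-fluorobenzaldehyde (1.1 equiv)
Product: 4 3,5-dibromo-2-(3,4,5-tribromo-2-iodophenoxy)benzaldehyde
Conditions: K2CO3 (1.5 equiv), DMF, 80 °C, 12 h
Reagents that add atoms: none
Why: Nucleophilic aromatic substitution (addition–elimination) in which the phenoxide of 2 displaces fluoride, the only halogen ortho to the formyl group of 3, while the aryl bromides and the aryl iodide stay inert in the absence of a metal catalyst.

Step 3
Reactants: 4 3,5-dibromo-2-(3,4,5-tribromo-2-iodophenoxy)benzaldehyde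
Product: 6 3,5-dibromo-2-(3,4,5-tribromo-2-iodophenoxy)phenol, via aryl formate 5 (not isolated)
Conditions: mCPBA (2.0 equiv), CH2Cl2, 0 → 40 °C, 24 h; wash with aq Na2SO3; then MeOH, HCl (cat.), 40 °C, 2 h
Reagents that add atoms: mCPBA, OOC(=O)c1cccc(Cl)c1
Why: Baeyer–Villiger (Dakin-type) oxidation in which the aryl group, helped by its ortho aryloxy donor, migrates from carbon to oxygen in the peracid adduct to give the formate, which methanol cleaves, and any iodane formed at the aryl iodide is reduced back by the sulfite wash.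

Step 4
Reactants: 7 neopentyl alcohol (2,2-dimethylpropan-1-ol)
Product: 8 neopentyl chlorosulfate (2,2-dimethylpropyl sulfurochloridate)
Conditions: SO2Cl2 (1.0 equiv), pyridine (1.0 equiv), Et2O, −78 °C → rt, 2 h; filter, distil under reduced pressure
Reagents that add atoms: sulfuryl chloride, O=S(=O)(Cl)Cl
Why: O-sulfonylation of a primary alcohol by sulfuryl chloride stops at the chlorosulfate because the neopentyl carbon resists SN2 attack by chloride.

Step 5
Reactants: 6 3,5-dibromo-2-(3,4,5-tribromo-2-iodophenoxy)phenol; 8 neopentyl chlorosulfate (1.5 equiv)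
Product: 9 3,5-dibromo-2-(3,4,5-tribromo-2-iodophenoxy)phenyl neopentyl sulfate
Conditions: NaN(SiMe3)2 (1.1 equiv), THF–DMPU (9:1), −78 °C, 15 min; then 8, −78 °C → rt, 12 h
Reagents that add atoms: none
Why: Sulfonyl transfer in which the sodium phenoxide attacks sulfur and displaces chloride, giving a sulfate diester that is both the latent sulfate of the target and the cap that keeps this oxygen from attacking ring B later.

Step 6
Reactants: 9 3,5-dibromo-2-(3,4,5-tribromo-2-iodophenoxy)phenyl neopentyl sulfate; 10 (5-bromo-2-methoxyphenyl)boronic acid (1.3 equiv)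
Product: 12 (5-bromo-2-methoxyphenyl){2,3,4-tribromo-6-[2,4-dibromo-6-(neopentyloxysulfonyloxy)phenoxy]phenyl}iodonium tosylate, via hydroxy(tosyloxy)iodoarene 11 (not isolated)
Conditions: mCPBA (1.1 equiv), TsOH·H2O (1.1 equiv), CH2Cl2–CF3CH2OH (1:1), rt → 40 °C, 4 h; then 10, rt, 4 h; precipitate with Et2O
Reagents that add atoms: p-toluenesulfonic acid monohydrate, Cc1ccc(cc1)S(=O)(=O)O.O; mCPBA, OOC(=O)c1cccc(Cl)c1 (its oxygen stays only in 11)
Why: Oxidation of the aryl iodide to a [hydroxy(tosyloxy)iodo]arene followed by boron-to-iodine aryl exchange (ipso substitution of the boronic acid at trivalent iodine) should give the unsymmetrical diaryliodonium salt regiospecifically, and ring A has no free carbon ortho to its ether oxygen, so no cyclic iodonium salt can form.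

Step 7
Reactants: 12 (5-bromo-2-methoxyphenyl){2,3,4-tribromo-6-[2,4-dibromo-6-(neopentyloxysulfonyloxy)phenoxy]phenyl}iodonium tosylate
Product: 15 3,5-dibromo-2-[3,4,5-tribromo-2-(4-bromo-2-iodophenoxy)phenoxy]phenyl neopentyl sulfate, via hydroxyaryl iodonium bromide 13 (not isolated), via iodonium phenolate zwitterion 14 (not isolated)
Conditions: BBr3 (3 equiv), CH2Cl2, −78 → 0 °C, 2 h; MeOH at −78 °C, evaporate; then NaHCO3 (6 equiv), MeCN–H2O (9:1), 0.01 M, rt → 50 °C, 6 h, dark
Reagents that add atoms: none
Why: BBr3 cleaves the aryl methyl ether by SN2 attack of bromide on the O-methyl carbon, and hydrogen carbonate then deprotonates the acidified phenol 13 to the iodonium phenolate 14. In 14 the phenolate oxygen attacks C2 of ring B, the ipso carbon on iodine, through a five-membered spiro σ-complex-like transition state while the bond from that carbon to iodine breaks and iodine drops from trivalent to monovalent without leaving ring C; this is a 1,4 shift of aryl from iodine to oxygen, the known rearrangement of aryliodonium phenolates (ortho-hydroxy diaryliodonium salts) to 2-iodo diaryl ethers, in essence an intramolecular SNAr with an iodoarene as nucleofuge. No ring is closed and no stereocentre is formed. The step needs the phenolate to take ring B within its own molecule rather than from another one, and this is secured by the geometry (its own ring cannot be attacked), by the electron-poor ring B whose two ortho substituents speed ipso substitution and leave no ortho hydrogen for aryne formation, by high dilution and by a weak, non-nucleophilic base. Ring A cannot compete because its oxygen is held as the sulfate diester, which closes the path to a dibenzodioxin.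

Step 8
Reactants: 15 3,5-dibromo-2-[3,4,5-tribromo-2-(4-bromo-2-iodophenoxy)phenoxy]phenyl neopentyl sulfate
Product: 17 3,5-dibromo-2-[3,4,5-tribromo-2-(4-bromo-2-iodophenoxy)phenoxy]phenyl hydrogen sulfate (bromoiesol B sulfate), via sodium aryl sulfate 16 (not isolated)
Conditions: NaN3 (1.1 equiv), DMF, 70 °C, 16 h (behind a shield, neopentyl azide kept in solution); evaporate, desalt on a short C18 plug (H2O, then MeOH), dry; then HCl (1.0 equiv, 4 M in 1,4-dioxane), dry MeCN, 0 °C, 10 min; filter off NaCl; evaporate below 20 °C; store at −20 °C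
Reagents that add atoms: none
Why: SN2 dealkylation in which azide attacks the neopentyl carbon and the aryl sulfate monoanion leaves (the known deprotection of neopentyl sulfate esters), aryl halides and diaryl ethers being inert without a metal, after which one equivalent of HCl in dry MeCN should give the hydrogen sulfate while NaCl precipitates.

Compound list
1 | 3,4,5-tribromophenol | Oc1cc(Br)c(Br)c(Br)c1 | starting material
2 | 3,4,5-tribromo-2-iodophenol | Oc1cc(Br)c(Br)c(Br)c1I | intermediate
3 | 3,5-dibromo-2-fluorobenzaldehyde | O=Cc1cc(Br)cc(Br)c1F | starting material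
4 | 3,5-dibromo-2-(3,4,5-tribromo-2-iodophenoxy)benzaldehyde | O=Cc1cc(Br)cc(Br)c1Oc1cc(Br)c(Br)c(Br)c1I | intermediate
5 | 3,5-dibromo-2-(3,4,5-tribromo-2-iodophenoxy)phenyl formate | O=COc1cc(Br)cc(Br)c1Oc1cc(Br)c(Br)c(Br)c1I | intermediate
6 | 3,5-dibromo-2-(3,4,5-tribromo-2-iodophenoxy)phenol | Oc1cc(Br)cc(Br)c1Oc1cc(Br)c(Br)c(Br)c1I | intermediate
7 | neopentyl alcohol (2,2-dimethylpropan-1-ol) | CC(C)(C)CO | starting material
8 | neopentyl chlorosulfate (2,2-dimethylpropyl sulfurochloridate) | CC(C)(C)COS(=O)(=O)Cl | intermediate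
9 | 3,5-dibromo-2-(3,4,5-tribromo-2-iodophenoxy)phenyl neopentyl sulfate | CC(C)(C)COS(=O)(=O)Oc1cc(Br)cc(Br)c1Oc1cc(Br)c(Br)c(Br)c1I | intermediate
10 | (5-bromo-2-methoxyphenyl)boronic acid | COc1ccc(Br)cc1B(O)O | starting material
11 | 3,5-dibromo-2-{3,4,5-tribromo-2-[hydroxy(tosyloxy)-λ3-iodanyl]phenoxy}phenyl neopentyl sulfate | CC(C)(C)COS(=O)(=O)Oc1cc(Br)cc(Br)c1Oc1cc(Br)c(Br)c(Br)c1I(O)OS(=O)(=O)c1ccc(C)cc1 | intermediate
12 | (5-bromo-2-methoxyphenyl){2,3,4-tribromo-6-[2,4-dibromo-6-(neopentyloxysulfonyloxy)phenoxy]phenyl}iodonium tosylate | CC(C)(C)COS(=O)(=O)Oc1cc(Br)cc(Br)c1Oc1cc(Br)c(Br)c(Br)c1[I+]c1cc(Br)ccc1OC.Cc1ccc(cc1)S(=O)(=O)[O-] | intermediate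
13 | (5-bromo-2-hydroxyphenyl){2,3,4-tribromo-6-[2,4-dibromo-6-(neopentyloxysulfonyloxy)phenoxy]phenyl}iodonium bromide (counter-ion taken as bromide) | CC(C)(C)COS(=O)(=O)Oc1cc(Br)cc(Br)c1Oc1cc(Br)c(Br)c(Br)c1[I+]c1cc(Br)ccc1O.[Br-] | intermediate
14 | 4-bromo-2-({2,3,4-tribromo-6-[2,4-dibromo-6-(neopentyloxysulfonyloxy)phenoxy]phenyl}iodonio)phenolate (zwitterion) | CC(C)(C)COS(=O)(=O)Oc1cc(Br)cc(Br)c1Oc1cc(Br)c(Br)c(Br)c1[I+]c1cc(Br)ccc1[O-] | intermediate
15 | 3,5-dibromo-2-[3,4,5-tribromo-2-(4-bromo-2-iodophenoxy)phenoxy]phenyl neopentyl sulfate | CC(C)(C)COS(=O)(=O)Oc1cc(Br)cc(Br)c1Oc1cc(Br)c(Br)c(Br)c1Oc1ccc(Br)cc1I | intermediate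
16 | sodium 3,5-dibromo-2-[3,4,5-tribromo-2-(4-bromo-2-iodophenoxy)phenoxy]phenyl sulfate | [Na+].[O-]S(=O)(=O)Oc1cc(Br)cc(Br)c1Oc1cc(Br)c(Br)c(Br)c1Oc1ccc(Br)cc1I | intermediate
17 | bromoiesol B sulfate, 3,5-dibromo-2-[3,4,5-tribromo-2-(4-bromo-2-iodophenoxy)phenoxy]phenyl hydrogen sulfate (achiral) | O=S(=O)(O)Oc1cc(Br)cc(Br)c1Oc1cc(Br)c(Br)c(Br)c1Oc1ccc(Br)cc1I | target

Total step count: 8. Longest linear sequence: 7 (steps 1, 2, 3, 5, 6, 7 and 8; step 4 makes the sulfating reagent).

Steps most likely to fail

Step 7. The Lewis acid could attack the sulfate diester or pass bromide to the iodonium centre before the methyl ether is cleaved, and the freed phenolate could arylate a second molecule and give oligomers instead of shifting ring B within its own molecule. The fallback would set out from 9 and make the same ether bond by intermolecular ligand coupling. Compound 9 would be oxidised to 11 as in step 6 and trapped with 1,3,5-trimethoxybenzene F1 to give {2,3,4-tribromo-6-[2,4-dibromo-6-(neopentyloxysulfonyloxy)phenoxy]phenyl}(2,4,6-trimethoxyphenyl)iodonium tosylate F2. The salt F2 would then be treated with 4-bromo-2-iodophenol F3 and K2CO3 in MeCN at rt to 40 °C. The phenoxide of F3 should bind to trivalent iodine and couple with the electron-poor, doubly ortho-substituted ring B, the trimethoxyphenyl group staying on iodine, and the fallback would come back to the route at 15.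

Step 6. Oxidation of the very electron-poor iodide, flanked on both sides, could stall, or boron-to-iodine exchange at the crowded centre could be so slow that the peracid consumes the boronic acid. The fallback would set out from 9 and reverse the roles of the two rings. Iodine–magnesium exchange (i-PrMgCl·LiCl, THF, −78 °C) would give {2,3,4-tribromo-6-[2,4-dibromo-6-(neopentyloxysulfonyloxy)phenoxy]phenyl}magnesium chloride F4, which Me3SnCl would trap at −78 °C as 3,5-dibromo-2-[3,4,5-tribromo-2-(trimethylstannyl)phenoxy]phenyl neopentyl sulfate F5. Separately, 4-bromo-2-iodoanisole F6, an easily oxidised iodide, would be converted with mCPBA and TsOH·H2O into 4-bromo-2-[hydroxy(tosyloxy)-λ3-iodanyl]-1-methoxybenzene F7. Tin-to-iodine exchange between F5 and F7 in CH2Cl2 should give the same iodonium tosylate, and the fallback would come back to the route at 12.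

Step 8. Azide could attack sulfur instead of the neopentyl carbon and expel the acidic phenoxide, or the free acid could hydrolyse during isolation. The fallback would set out from 15 and use this sulfur–oxygen cleavage on purpose: NaOMe in MeOH–THF at 0 °C would give bromoiesol B, 3,5-dibromo-2-[3,4,5-tribromo-2-(4-bromo-2-iodophenoxy)phenoxy]phenol F8. Direct O-sulfation of F8 with SO3·pyridine in pyridine at 40 °C would then give pyridinium 3,5-dibromo-2-[3,4,5-tribromo-2-(4-bromo-2-iodophenoxy)phenoxy]phenyl sulfate F9, and proton exchange of F9 on a sulfonic acid resin in cold MeOH would bring the fallback back to the route at 17.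

Further compounds
F1 | step 7 | 1,3,5-trimethoxybenzene | COc1cc(OC)cc(OC)c1
F2 | step 7 | {2,3,4-tribromo-6-[2,4-dibromo-6-(neopentyloxysulfonyloxy)phenoxy]phenyl}(2,4,6-trimethoxyphenyl)iodonium tosylate | CC(C)(C)COS(=O)(=O)Oc1cc(Br)cc(Br)c1Oc1cc(Br)c(Br)c(Br)c1[I+]c1c(OC)cc(OC)cc1OC.Cc1ccc(cc1)S(=O)(=O)[O-]
F3 | step 7 | 4-bromo-2-iodophenol | Oc1ccc(Br)cc1I
F4 | step 6 | {2,3,4-tribromo-6-[2,4-dibromo-6-(neopentyloxysulfonyloxy)phenoxy]phenyl}magnesium chloride | CC(C)(C)COS(=O)(=O)Oc1cc(Br)cc(Br)c1Oc1cc(Br)c(Br)c(Br)c1[Mg]Cl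
F5 | step 6 | 3,5-dibromo-2-[3,4,5-tribromo-2-(trimethylstannyl)phenoxy]phenyl neopentyl sulfate | CC(C)(C)COS(=O)(=O)Oc1cc(Br)cc(Br)c1Oc1cc(Br)c(Br)c(Br)c1[Sn](C)(C)C
F6 | step 6 | 4-bromo-2-iodoanisole (4-bromo-2-iodo-1-methoxybenzene) | COc1ccc(Br)cc1I
F7 | step 6 | 4-bromo-2-[hydroxy(tosyloxy)-λ3-iodanyl]-1-methoxybenzene | COc1ccc(Br)cc1I(O)OS(=O)(=O)c1ccc(C)cc1
F8 | step 8 | 3,5-dibromo-2-[3,4,5-tribromo-2-(4-bromo-2-iodophenoxy)phenoxy]phenol (bromoiesol B) | Oc1cc(Br)cc(Br)c1Oc1cc(Br)c(Br)c(Br)c1Oc1ccc(Br)cc1I
F9 | step 8 | pyridinium 3,5-dibromo-2-[3,4,5-tribromo-2-(4-bromo-2-iodophenoxy)phenoxy]phenyl sulfate | c1cc[nH+]cc1.[O-]S(=O)(=O)Oc1cc(Br)cc(Br)c1Oc1cc(Br)c(Br)c(Br)c1Oc1ccc(Br)cc1I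
A1 | direct plan | 1-(4-bromo-2-iodophenoxy)propan-2-one | CC(=O)COc1ccc(Br)cc1I
A2 | direct plan | sodium nitromalonaldehyde (sodium 2-nitro-3-oxoprop-1-en-1-olate) | O=CC(=C[O-])[N+](=O)[O-].[Na+]
A3 | direct plan | 2,6-dibromo-4-methoxy-3-[3,4,5-tribromo-2-(4-bromo-2-iodophenoxy)phenoxy]aniline | COc1cc(Br)c(N)c(Br)c1Oc1cc(Br)c(Br)c(Br)c1Oc1ccc(Br)cc1I
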